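**Plan**
1. Cuts (isoflavanone numbering, ring B primed): the O–Si bonds at O7 and O2' first, then C2–C3 of ring C, then the diazo group at C3, then C3–C1'. On ring B the cuts are O4'–Me, C1'–Br and the C5'–allyl bond.
2. Enabling feature: C2 is a bare CH2 bonded only to O1 and C3. It can therefore travel as the methyl of a methoxy group on C8a of ring A, ortho to the C4 carbonyl. C3 lies between C4=O and C1' and can be a diazo carbon, then a carbene carbon.
3. Ring B, forward: 2-methoxyresorcinol is monosilylated at O2' and prenylated at O4'. An aromatic Claisen shift places the 1,1-dimethylallyl group on C5', then C1' is brominated and O4' is methylated.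
4. Joining: the bromide arylates the enolate of silylated 4'-hydroxy-2'-methoxyacetophenone (C3–C1'), and diazo transfer follows at C3. Rings A and B are bought; ring C is the only ring made and it closes last.
5. Stereochemistry: C3 (R) is the only stereocentre. The chiral dirhodium carboxylate sets it during ring closure, and only a weakly acidic desilylation follows.

Key step: step 9

Assumption: models cannot predict with certainty which C3 configuration Rh2(S-PTTL)4 (dirhodium tetrakis[N-phthaloyl-(S)-tert-leucinate]) induces on this substrate. The S catalyst is written for 3R, and Rh2(R-PTTL)4 replaces it if a first trial shows the opposite sense.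

**Step 1**
Reactants: 1 2-methoxyresorcinol
Product: 2 3-[(tert-butyldiphenylsilyl)oxy]-2-methoxyphenol
Conditions: TBDPSCl (0.9 equiv), imidazole, DMF, 0 °C to rt
Reagents that add atoms: tert-butyldiphenylsilyl chloride (TBDPSCl), CC(C)(C)[Si](Cl)(c1ccccc1)c1ccccc1
Why: Silyl ether formation with imidazole catalysis on a symmetric diol, whose two hydroxyls are equivalent so that only one mono-ether can arise and is separated from unreacted diol and bis-ether, installs the one class of O2' protection that will later offer the carbene no C–H bond within reach.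

**Step 2**
Reactants: 2 3-[(tert-butyldiphenylsilyl)oxy]-2-methoxyphenol; 3 prenyl bromide
Product: 4 tert-butyl{2-methoxy-3-[(3-methylbut-2-en-1-yl)oxy]phenoxy}diphenylsilane
Conditions: K2CO3, dry acetone, rt to 45 °C
Reagents that add atoms: none
Why: Williamson ether synthesis, in which the single free phenoxide displaces the primary allylic bromide in an SN2 reaction under weakly basic, anhydrous conditions that a bulky aryl silyl ether tolerates.

**Step 3**
Reactants: 4 tert-butyl{2-methoxy-3-[(3-methylbut-2-en-1-yl)oxy]phenoxy}diphenylsilane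
Product: 6 3-[(tert-butyldiphenylsilyl)oxy]-2-methoxy-6-(2-methylbut-3-en-2-yl)phenol, via ortho-dienone 5 (not isolated)
Conditions: N,N-diethylaniline, 190 °C, sealed tube, argon
Reagents that add atoms: none
Why: Aromatic Claisen rearrangement, a suprafacial [3,3] shift that hands the tertiary terminus of the prenyl group to C5', the only hydrogen-bearing ortho carbon, after which the basic solvent speeds enolisation of dienone 5 so that a following Cope shift to the para carbon C1', already crowded by the neighbouring silyl ether, should not keep pace.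

**Step 4**
Reactants: 6 3-[(tert-butyldiphenylsilyl)oxy]-2-methoxy-6-(2-methylbut-3-en-2-yl)phenol
Product: 7 4-bromo-3-[(tert-butyldiphenylsilyl)oxy]-2-methoxy-6-(2-methylbut-3-en-2-yl)phenol
Conditions: NBS (1 equiv), CH2Cl2/MeCN, −40 to 0 °C, dark
Reagents that add atoms: N-bromosuccinimide (NBS), O=C1CCC(=O)N1Br
Why: Electrophilic aromatic bromination of a phenol, directed by the free 4'-hydroxyl whose two ortho carbons are occupied, so that the para carbon C1' is the only strongly activated site, and run cold so that the electron-rich ring consumes NBS before the hindered monosubstituted alkene can react.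

**Step 5**
Reactants: 7 4-bromo-3-[(tert-butyldiphenylsilyl)oxy]-2-methoxy-6-(2-methylbut-3-en-2-yl)phenol
Product: 8 [6-bromo-2,3-dimethoxy-4-(2-methylbut-3-en-2-yl)phenoxy](tert-butyl)diphenylsilane
Conditions: MeI, K2CO3, dry acetone, 40 °C
Reagents that add atoms: iodomethane (MeI), CI
Why: Williamson O-methylation, in which the small electrophile reaches the phenoxide flanked by the methoxy and tert-alkyl groups while aryl bromide, alkene and silyl ether are untouched by K2CO3 in dry acetone.

**Step 6**
Reactants: 9 4'-hydroxy-2'-methoxyacetophenone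
Product: 10 4'-[(tert-butyldiphenylsilyl)oxy]-2'-methoxyacetophenone
Conditions: TBDPSCl, imidazole, DMF, rt
Reagents that add atoms: tert-butyldiphenylsilyl chloride (TBDPSCl), CC(C)(C)[Si](Cl)(c1ccccc1)c1ccccc1
Why: Silyl ether formation with imidazole catalysis on the only hydroxyl group, giving the same protecting group as on ring B so that one final operation frees both phenols.

**Step 7**
Reactants: 8 [6-bromo-2,3-dimethoxy-4-(2-methylbut-3-en-2-yl)phenoxy](tert-butyl)diphenylsilane; 10 4'-[(tert-butyldiphenylsilyl)oxy]-2'-methoxyacetophenone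
Product: 11 2-{2-[(tert-butyldiphenylsilyl)oxy]-3,4-dimethoxy-5-(2-methylbut-3-en-2-yl)phenyl}-1-{4-[(tert-butyldiphenylsilyl)oxy]-2-methoxyphenyl}ethan-1-one
Conditions: Pd2(dba)3 (cat), XPhos, K3PO4, toluene, 90 °C
Reagents that add atoms: none
Why: Palladium-catalysed α-arylation of a ketone enolate (oxidative addition of zerovalent palladium into the C1'–Br bond, enolate binding, C–C reductive elimination promoted by the bulky biaryl phosphine), with K3PO4 as a base mild enough for aryl silyl ethers and with monoarylation secured because product 11 rests as its hindered, stabilised enolate.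

**Step 8**
Reactants: 11 2-{2-[(tert-butyldiphenylsilyl)oxy]-3,4-dimethoxy-5-(2-methylbut-3-en-2-yl)phenyl}-1-{4-[(tert-butyldiphenylsilyl)oxy]-2-methoxyphenyl}ethan-1-one
Product: 12 2-diazo-2-{2-[(tert-butyldiphenylsilyl)oxy]-3,4-dimethoxy-5-(2-methylbut-3-en-2-yl)phenyl}-1-{4-[(tert-butyldiphenylsilyl)oxy]-2-methoxyphenyl}ethan-1-one
Conditions: p-ABSA, DBU, dry MeCN, 0 °C to rt
Reagents that add atoms: 4-acetamidobenzenesulfonyl azide (p-ABSA), CC(=O)Nc1ccc(S(=O)(=O)N=[N+]=[N-])cc1
Why: Regitz diazo transfer, feasible without prior activation because the C3 methylene is acidified by both the aryl ketone and ring B, so that DBU generates enough enolate to attack the terminal nitrogen of the sulfonyl azide and the triazene collapses to diazoketone and sulfonamide.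

**Step 9**
Reactants: 12 2-diazo-2-{2-[(tert-butyldiphenylsilyl)oxy]-3,4-dimethoxy-5-(2-methylbut-3-en-2-yl)phenyl}-1-{4-[(tert-butyldiphenylsilyl)oxy]-2-methoxyphenyl}ethan-1-one
Product: 14 (3R)-7,2'-bis-O-(tert-butyldiphenylsilyl)pervilleanone, via rhodium carbene 13 (not isolated)
Conditions: Rh2(S-PTTL)4 (2 mol %), toluene, 4 Å molecular sieves, 0 °C to rt, slow addition of 12
Reagents that add atoms: none
Why: The diazo carbon of 12 binds an axial rhodium site of the dirhodium tetracarboxylate, N2 leaves, and the donor/acceptor carbene 13 (ring B as donor, the C4 acyl group as acceptor) takes up a methoxy C–H bond through a concerted, asynchronous three-centre transition state in which hydride-like transfer to C3 runs ahead of C2–C3 bond formation, the positive charge building on C2 being stabilised by O1. The closest known reaction type is the chiral dirhodium carboxylate catalysed intramolecular C–H insertion of 2-alkoxyaryl α-diazoketones to chroman-4-ones, together with the insertion of aryl-substituted rhodium carbenes into methyl ethers. Ring C closes by a formal 1,6 C–H insertion, the six ring members being C3, C4, C4a, C8a, O1 and C2. C3 is the only new stereocentre: hydrogen and C2 arrive on the carbene face left open by the pocket of the four N-phthaloyl-tert-leucinate ligands as rhodium departs from the other face, so the catalyst antipode decides R or S, and the neutral, aprotic medium keeps the acidic C3–H centre as formed. The step needs site selectivity for the ring A methoxy group: C3 has no β-hydrogen to shift, O2' carries a silyl group with no C–H bond within five- or six-membered reach (any alkyl or acetal group there would win by 1,5-insertion), the 3'-methoxy and the 5'-vinyl group sit meta to C1' and cannot fold back, and slow addition keeps intermolecular cyclopropanation and carbene dimerisation down. Attack of O1 on the carbene gives a five-membered oxonium ylide, but a methyl group is a poor migrating group, so this path should revert to 13 and drain into insertion.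

**Step 10**
Reactants: 14 (3R)-7,2'-bis-O-(tert-butyldiphenylsilyl)pervilleanone
Product: 15 (3R)-pervilleanone
Conditions: HF·pyridine, THF, 0 °C to rt, polyethylene vessel; pH 7 phosphate buffer
Reagents that add atoms: none
Why: Fluoride-driven cleavage of aryl silyl ethers through Si–F bond formation, carried out in a weakly acidic medium in which no enolate of the C4 ketone is formed, so that C3 keeps its R configuration while methyl ethers and the vinyl group are inert.

**Compound list**
1 | 2-methoxyresorcinol (2-methoxybenzene-1,3-diol) | COc1c(O)cccc1O | starting material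
2 | 3-[(tert-butyldiphenylsilyl)oxy]-2-methoxyphenol | COc1c(O)cccc1O[Si](c1ccccc1)(c1ccccc1)C(C)(C)C | intermediate
3 | prenyl bromide (1-bromo-3-methylbut-2-ene) | CC(C)=CCBr | starting material
4 | tert-butyl{2-methoxy-3-[(3-methylbut-2-en-1-yl)oxy]phenoxy}diphenylsilane | COc1c(OCC=C(C)C)cccc1O[Si](c1ccccc1)(c1ccccc1)C(C)(C)C | intermediate
5 | 3-[(tert-butyldiphenylsilyl)oxy]-2-methoxy-6-(2-methylbut-3-en-2-yl)cyclohexa-2,4-dien-1-one (racemic, transient) | C=CC(C)(C)C1C=CC(O[Si](c2ccccc2)(c2ccccc2)C(C)(C)C)=C(OC)C1=O | intermediate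
6 | 3-[(tert-butyldiphenylsilyl)oxy]-2-methoxy-6-(2-methylbut-3-en-2-yl)phenol | C=CC(C)(C)c1ccc(O[Si](c2ccccc2)(c2ccccc2)C(C)(C)C)c(OC)c1O | intermediate
7 | 4-bromo-3-[(tert-butyldiphenylsilyl)oxy]-2-methoxy-6-(2-methylbut-3-en-2-yl)phenol | C=CC(C)(C)c1cc(Br)c(O[Si](c2ccccc2)(c2ccccc2)C(C)(C)C)c(OC)c1O | intermediate
8 | [6-bromo-2,3-dimethoxy-4-(2-methylbut-3-en-2-yl)phenoxy](tert-butyl)diphenylsilane (ring B bromide) | C=CC(C)(C)c1cc(Br)c(O[Si](c2ccccc2)(c2ccccc2)C(C)(C)C)c(OC)c1OC | intermediate
9 | 4'-hydroxy-2'-methoxyacetophenone | CC(=O)c1ccc(O)cc1OC | starting material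
10 | 4'-[(tert-butyldiphenylsilyl)oxy]-2'-methoxyacetophenone | CC(=O)c1ccc(O[Si](c2ccccc2)(c2ccccc2)C(C)(C)C)cc1OC | intermediate
11 | 2-{2-[(tert-butyldiphenylsilyl)oxy]-3,4-dimethoxy-5-(2-methylbut-3-en-2-yl)phenyl}-1-{4-[(tert-butyldiphenylsilyl)oxy]-2-methoxyphenyl}ethan-1-one (deoxybenzoin) | C=CC(C)(C)c1cc(CC(=O)c2ccc(O[Si](c3ccccc3)(c3ccccc3)C(C)(C)C)cc2OC)c(O[Si](c2ccccc2)(c2ccccc2)C(C)(C)C)c(OC)c1OC | intermediate
12 | 2-diazo derivative of 11 (aryl diazoketone, diazo group on C3) | C=CC(C)(C)c1cc(C(=[N+]=[N-])C(=O)c2ccc(O[Si](c3ccccc3)(c3ccccc3)C(C)(C)C)cc2OC)c(O[Si](c2ccccc2)(c2ccccc2)C(C)(C)C)c(OC)c1OC | intermediate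
13 | rhodium carbene from 12 ([Rh] stands for the Rh2(S-PTTL)4 unit bound through one rhodium, ligands not drawn) | C=CC(C)(C)c1cc(C(=[Rh])C(=O)c2ccc(O[Si](c3ccccc3)(c3ccccc3)C(C)(C)C)cc2OC)c(O[Si](c2ccccc2)(c2ccccc2)C(C)(C)C)c(OC)c1OC | intermediate
14 | (3R)-7,2'-bis-O-(tert-butyldiphenylsilyl)pervilleanone | C=CC(C)(C)c1cc([C@@H]2COc3cc(O[Si](c4ccccc4)(c4ccccc4)C(C)(C)C)ccc3C2=O)c(O[Si](c2ccccc2)(c2ccccc2)C(C)(C)C)c(OC)c1OC | intermediate
15 | (3R)-pervilleanone | C=CC(C)(C)c1cc([C@@H]2COc3cc(O)ccc3C2=O)c(O)c(OC)c1OC | target

**Total step count:** 10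
**Longest linear sequence:** 9 (steps 1–5 and 7–10; step 6 is the one-step ring A branch)

**Steps most likely to fail**

**Step 9.** Insertion into a primary C–H bond through a six-membered transition state is slow. The carbene may therefore be diverted by methyl shift within the oxonium ylide, by Wolff rearrangement or by intermolecular attack on the vinyl group. Facial discrimination by the catalyst pocket may also be weak.

The fallback sets out from 8 and comes back at 14. It buys ring C and sets C3 by dynamic kinetic resolution.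
- Commercial 7-hydroxychroman-4-one is silylated (TBDPSCl, imidazole, DMF) to 7-[(tert-butyldiphenylsilyl)oxy]chroman-4-one F1.
- The enolate of this ketone is arylated with 8 (Pd2(dba)3, XPhos, K3PO4, toluene) to racemic 7,2'-bis-O-(tert-butyldiphenylsilyl)pervilleanone F2.
- Asymmetric transfer hydrogenation follows (RuCl(p-cymene)[(R,R)-TsDPEN], HCO2H/Et3N). C3 epimerises through the enol faster than the mismatched enantiomer is reduced, so this should give the cis alcohol (3R,4R)-7,2'-bis-O-(tert-butyldiphenylsilyl)pervilleanol F3.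
- Dess–Martin periodinane in CH2Cl2 restores the C4 ketone without touching C3 and gives 14.

The last two operations would also upgrade 14 of insufficient enantiomeric purity.

**Step 3.** The allyl unit may migrate on to the open para carbon by a Cope shift. The product may also react further at the reaction temperature, either by abnormal Claisen isomerisation or by ring closure of the phenol onto the alkene.

The fallback sets out from 1 and comes back at 7. Bromine goes on first and serves as the para blocking group.
- 1 is monobrominated at one of its two equivalent activated carbons (NBS, CH2Cl2/THF, −78 °C) to 4-bromo-2-methoxybenzene-1,3-diol F4.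
- The dianion of this diol (NaH, 2 equiv, DMF, 0 °C) is treated with one equivalent of 3. Alkylation should occur at the more basic and less hindered phenoxide para to bromine, giving 6-bromo-2-methoxy-3-[(3-methylbut-2-en-1-yl)oxy]phenol F5.
- The remaining hindered phenol is silylated (TBDPSCl, imidazole, DMAP, DMF, 40 °C) to {6-bromo-2-methoxy-3-[(3-methylbut-2-en-1-yl)oxy]phenoxy}(tert-butyl)diphenylsilane F6.
- Heating in N,N-diethylaniline runs the Claisen rearrangement through 4-bromo-3-[(tert-butyldiphenylsilyl)oxy]-2-methoxy-6-(2-methylbut-3-en-2-yl)cyclohexa-2,4-dien-1-one F7 and delivers 7.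

This order also avoids bromination in the presence of the alkene.

**Step 7.** Oxidative addition and reductive elimination next to the bulky silyl ether may be sluggish at the temperature needed. Base-induced loss of silyl groups and Heck-type consumption of the vinyl group may accompany the coupling.

The fallback sets out from 6 and 10 and comes back at 12. It arylates a ready-made diazo carbon at room temperature and so also bypasses step 8.
- 6 is iodinated para to the free hydroxyl (NIS, MeCN, −20 °C) to 3-[(tert-butyldiphenylsilyl)oxy]-4-iodo-2-methoxy-6-(2-methylbut-3-en-2-yl)phenol F8.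
- Methylation (MeI, K2CO3, acetone) gives tert-butyl[6-iodo-2,3-dimethoxy-4-(2-methylbut-3-en-2-yl)phenoxy]diphenylsilane F9.
- Ketone 10 undergoes detrifluoroacetylative diazo transfer. LiN(SiMe3)2 and CF3CO2CH2CF3 in THF at −78 °C give 1-{4-[(tert-butyldiphenylsilyl)oxy]-2-methoxyphenyl}-4,4,4-trifluorobutane-1,3-dione F10. Treatment with p-ABSA, Et3N and H2O in MeCN then gives 2-diazo-1-{4-[(tert-butyldiphenylsilyl)oxy]-2-methoxyphenyl}ethan-1-one F11.
- Palladium-catalysed C–H arylation of the acyldiazomethane with the aryl iodide (Pd(PPh3)4, Ag2CO3, Et3N, toluene, rt) joins the two pieces to 12.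

**Further compounds**
F1 | step 9 | 7-[(tert-butyldiphenylsilyl)oxy]chroman-4-one | O=C1CCOc2cc(O[Si](c3ccccc3)(c3ccccc3)C(C)(C)C)ccc21
F2 | step 9 | racemic 7,2'-bis-O-(tert-butyldiphenylsilyl)pervilleanone | C=CC(C)(C)c1cc(C2COc3cc(O[Si](c4ccccc4)(c4ccccc4)C(C)(C)C)ccc3C2=O)c(O[Si](c2ccccc2)(c2ccccc2)C(C)(C)C)c(OC)c1OC
F3 | step 9 | (3R,4R)-7,2'-bis-O-(tert-butyldiphenylsilyl)pervilleanol (cis-isoflavan-4-ol) | C=CC(C)(C)c1cc([C@@H]2COc3cc(O[Si](c4ccccc4)(c4ccccc4)C(C)(C)C)ccc3[C@@H]2O)c(O[Si](c2ccccc2)(c2ccccc2)C(C)(C)C)c(OC)c1OC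
F4 | step 3 | 4-bromo-2-methoxybenzene-1,3-diol | COc1c(O)ccc(Br)c1O
F5 | step 3 | 6-bromo-2-methoxy-3-[(3-methylbut-2-en-1-yl)oxy]phenol | COc1c(OCC=C(C)C)ccc(Br)c1O
F6 | step 3 | {6-bromo-2-methoxy-3-[(3-methylbut-2-en-1-yl)oxy]phenoxy}(tert-butyl)diphenylsilane | COc1c(OCC=C(C)C)ccc(Br)c1O[Si](c1ccccc1)(c1ccccc1)C(C)(C)C
F7 | step 3 | 4-bromo-3-[(tert-butyldiphenylsilyl)oxy]-2-methoxy-6-(2-methylbut-3-en-2-yl)cyclohexa-2,4-dien-1-one | C=CC(C)(C)C1C=C(Br)C(O[Si](c2ccccc2)(c2ccccc2)C(C)(C)C)=C(OC)C1=O
F8 | step 7 | 3-[(tert-butyldiphenylsilyl)oxy]-4-iodo-2-methoxy-6-(2-methylbut-3-en-2-yl)phenol | C=CC(C)(C)c1cc(I)c(O[Si](c2ccccc2)(c2ccccc2)C(C)(C)C)c(OC)c1O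
F9 | step 7 | tert-butyl[6-iodo-2,3-dimethoxy-4-(2-methylbut-3-en-2-yl)phenoxy]diphenylsilane | C=CC(C)(C)c1cc(I)c(O[Si](c2ccccc2)(c2ccccc2)C(C)(C)C)c(OC)c1OC
F10 | step 7 | 1-{4-[(tert-butyldiphenylsilyl)oxy]-2-methoxyphenyl}-4,4,4-trifluorobutane-1,3-dione | COc1cc(O[Si](c2ccccc2)(c2ccccc2)C(C)(C)C)ccc1C(=O)CC(=O)C(F)(F)F
F11 | step 7 | 2-diazo-1-{4-[(tert-butyldiphenylsilyl)oxy]-2-methoxyphenyl}ethan-1-one | COc1cc(O[Si](c2ccccc2)(c2ccccc2)C(C)(C)C)ccc1C(=O)C=[N+]=[N-]
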